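**Retrosynthetic overview**

1. Penicanesin D is traced back to its dimethyl ether by BCl3 cleavage of the central aryl methyl ether; the C3(pyranone)–CH2(benzyl) bond is made by Knoevenagel condensation and Hantzsch-ester reduction between an aryl aldehyde and 4-hydroxy-6-[(2S)-2-hydroxypropyl]pyran-2-one.
2. The feature the strategy rests on is the benzene ring whose six carbons carry, in sequence, C–acetyl, C–OH, C–OH, C–OMe, C–H and C–CH2(pyranone). The three contiguous C–O carbons and the C–H carbon are the four carbons of a 1,2,3-trioxygenated silyl ketene-acetal diene; the C–acetyl and C–CH2 carbons are the two carbons of an acetyl alkyne.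
3. Benzene ring (formed first): Diels–Alder reaction of 1,2,3-trimethoxy-1-(trimethylsilyloxy)buta-1,3-diene with a 5-silyloxypent-3-yn-2-one, then loss of methanol. The diene comes from methyl methoxyacetate in three steps, the ynone from a propargyl silyl ether in one.
4. Pyranone ring (formed second, on a separate branch): lactonisation of a 3,5-dioxo ester made from the methyl acetoacetate dianion and the Weinreb amide of methyl (S)-3-hydroxybutanoate, which supplies the only stereocentre.
5. Order: benzene ring (step 5), pyranone ring (step 11), union of the two (step 13), demethylation (step 14).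

Key step: step 5

Remark on the chemistry: the enol ether made in step 2 is carried as an E/Z mixture because both isomers give the same dienolate; the racemic centres that appear transiently before aromatisation are of no consequence; the (S)-carbinol of the target is taken from the chiral pool and no bond to it is broken anywhere in the route.

**Route**

Step 1
Reactants: 1 methyl methoxyacetate; 2 N-methoxy-N-methylacetamide
Product: 4 methyl 2-methoxy-3-oxobutanoate, via lithium enolate 3 (not isolated)
Conditions: LiN(iPr)2, THF, −78 °C; then 2, −78 → 0 °C; 1 M HCl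
Reagents that add atoms: none
Why: Crossed Claisen condensation in which the preformed lithium ester enolate is C-acylated by the Weinreb amide, whose chelated tetrahedral adduct persists until the acidic quench, so that O-acylation and double acylation should not compete.

Step 2
Reactants: 4 methyl 2-methoxy-3-oxobutanoate
Product: 6 methyl 2,3-dimethoxybut-2-enoate (E/Z mixture), via dimethyl ketal 5 (not isolated)
Conditions: HC(OMe)3, MeOH, H2SO4 (cat.), 25 °C; then TsOH (cat.), 140 °C, MeOH distilled off
Reagents that add atoms: trimethyl orthoformate, COC(OC)OC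
Why: Acid-catalysed ketalisation by the orthoformate followed by thermal elimination of methanol (enol ether formation) should give the conjugated push–pull enoate, and any deconjugated isomer would lead to the same dienolate in step 3.

Step 3
Reactants: 6 methyl 2,3-dimethoxybut-2-enoate
Product: 8 1,2,3-trimethoxy-1-(trimethylsilyloxy)buta-1,3-diene, via lithium dienolate 7 (not isolated)
Conditions: LiN(iPr)2, THF, −78 °C; Me3SiCl, −78 → 25 °C; pentane, filtration, distillation
Reagents that add atoms: chlorotrimethylsilane, C[Si](C)(C)Cl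
Why: Kinetic γ-deprotonation of the β-alkoxy enoate and O-silylation of the extended enolate, the standard preparation of 1-alkoxy-1-silyloxy dienes (vinylogous silyl ketene acetals).

Step 4
Reactants: 9 tert-butyldimethyl(prop-2-yn-1-yloxy)silane; 2 N-methoxy-N-methylacetamide
Product: 11 5-{[tert-butyl(dimethyl)silyl]oxy}pent-3-yn-2-one, via lithium acetylide 10 (not isolated)
Conditions: n-BuLi, THF, −78 °C; then 2, −78 → 0 °C; cold 0.5 M HCl
Reagents that add atoms: none
Why: Weinreb ketone synthesis by acylation of the lithium acetylide, with an acidic quench so that the liberated hydroxylamine is protonated before it can add to the ynone.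

Step 5
Reactants: 8 1,2,3-trimethoxy-1-(trimethylsilyloxy)buta-1,3-diene; 11 5-{[tert-butyl(dimethyl)silyl]oxy}pent-3-yn-2-one
Product: 14 1-[6-({[tert-butyl(dimethyl)silyl]oxy}methyl)-2-hydroxy-3,4-dimethoxyphenyl]ethan-1-one, via cycloadduct 12 (not isolated), via aryl trimethylsilyl ether 13 (not isolated)
Conditions: PhMe, 25 → 80 °C; then SiO2, CH2Cl2, 25 °C; 0.1 M HCl, THF, 0 °C
Reagents that add atoms: none
Why: This is a thermal normal-demand Diels–Alder reaction of the electron-rich 1-alkoxy-1-silyloxy diene with the electron-poor alkyne, concerted but asynchronous (or, at the limit, Michael addition then ring closure), of the known type in which vinylogous silyl ketene acetals and acetylenic ketones or esters give oxygenated benzenes. The six-membered carbocycle closes in the (4+2) event itself by forming the bond from the diene CH2 terminus to the alkyne carbon β to the ketone (the one bearing CH2OSi) and the bond from the ketene-acetal carbon to the α carbon (the one bearing acetyl), giving the 1,4-cyclohexadiene 12. Acid-assisted 1,4-elimination of methanol from the ketal carbon and the ring CH2 should aromatise 12 to the silyl ether 13, and hydrolysis of its Si–O bond gives the phenol 14, hydrogen-bonded to the acetyl group. No stereocentre remains, since the ketal carbon of 12 forms racemic and is destroyed on aromatisation. The step needs regioselectivity and alkyne-over-carbonyl chemoselectivity: the first is secured by pairing the largest HOMO coefficient (terminal CH2 of the vinylogous ketene acetal) with the largest LUMO coefficient (the ynone β carbon), the second by working thermally without a Lewis acid, which would favour hetero-cycloaddition at C=O. The primary tert-butyldimethylsilyl ether is chosen to survive the brief dilute acid that removes the trimethylsilyl group, and the three ring oxygens emerge differentiated as free phenol, central methyl ether and outer methyl ether.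

Step 6
Reactants: 14 1-[6-({[tert-butyl(dimethyl)silyl]oxy}methyl)-2-hydroxy-3,4-dimethoxyphenyl]ethan-1-one
Product: 15 1-[2-hydroxy-6-(hydroxymethyl)-3,4-dimethoxyphenyl]ethan-1-one
Conditions: Bu4NF, AcOH, THF, 0 → 25 °C
Reagents that add atoms: none
Why: Buffered fluoride desilylation frees the primary alcohol without base-induced aldol chemistry and without the strong acid that would dehydrate the cyclic hemiketal tautomer of an ortho-acyl benzyl alcohol to an isobenzofuran.

Step 7
Reactants: 15 1-[2-hydroxy-6-(hydroxymethyl)-3,4-dimethoxyphenyl]ethan-1-one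
Product: 16 2-acetyl-3-hydroxy-4,5-dimethoxybenzaldehyde
Conditions: MnO2 (activated, excess), CH2Cl2, 25 °C
Reagents that add atoms: none
Why: Heterogeneous MnO2 oxidation is selective for the benzylic alcohol, stops at the aldehyde and should leave the chelated ortho-acyl phenol untouched.

Step 8
Reactants: 17 methyl (3S)-3-hydroxybutanoate
Product: 18 methyl (3S)-3-{[tert-butyl(dimethyl)silyl]oxy}butanoate
Conditions: t-BuMe2SiCl, imidazole, DMF, 25 °C
Reagents that add atoms: tert-butyldimethylsilyl chloride, CC(C)(C)[Si](C)(C)Cl
Why: Standard imidazole-promoted silylation masks the carbinol so that it cannot later close a dihydropyranone onto the diketone formed in step 10, and the stereocentre is not touched.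

Step 9
Reactants: 18 methyl (3S)-3-{[tert-butyl(dimethyl)silyl]oxy}butanoate
Product: 19 (3S)-3-{[tert-butyl(dimethyl)silyl]oxy}-N-methoxy-N-methylbutanamide
Conditions: MeNHOMe·HCl, i-PrMgCl, THF, −20 → 0 °C; cold 0.5 M HCl
Reagents that add atoms: N,O-dimethylhydroxylamine hydrochloride, CNOC.Cl
Why: Direct aminolysis of the ester by the chloromagnesium amide of N,O-dimethylhydroxylamine gives the Weinreb amide at low temperature, where β-elimination of the silyloxy group is not expected.

Step 10
Reactants: 20 methyl acetoacetate; 19 (3S)-3-{[tert-butyl(dimethyl)silyl]oxy}-N-methoxy-N-methylbutanamide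
Product: 22 methyl (7S)-7-{[tert-butyl(dimethyl)silyl]oxy}-3,5-dioxooctanoate, via acetoacetate dianion 21 (not isolated)
Conditions: 20 (excess), NaH, THF, 0 °C; n-BuLi, 0 °C; then 19, −78 → 0 °C; cold 0.5 M HCl
Reagents that add atoms: none
Why: Claisen-type γ-acylation of the β-keto ester dianion at its more nucleophilic terminal carbon by the Weinreb amide, whose chelated adduct prevents over-addition, with the carbinol centre lying β to the reacting carbonyl and therefore not epimerisable.

Step 11
Reactants: 22 methyl (7S)-7-{[tert-butyl(dimethyl)silyl]oxy}-3,5-dioxooctanoate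
Product: 23 6-[(2S)-2-{[tert-butyl(dimethyl)silyl]oxy}propyl]-4-hydroxy-2H-pyran-2-one
Conditions: DBU, PhMe, 80 °C
Reagents that add atoms: none
Why: Base-promoted enol lactonisation in which the C5 enolate oxygen attacks the ester and expels methanol, the usual closure of 3,5-dioxo esters to 4-hydroxy-2-pyranones.

Step 12
Reactants: 23 6-[(2S)-2-{[tert-butyl(dimethyl)silyl]oxy}propyl]-4-hydroxy-2H-pyran-2-one
Product: 24 4-hydroxy-6-[(2S)-2-hydroxypropyl]-2H-pyran-2-one
Conditions: aq. HF, MeCN, 25 °C
Reagents that add atoms: none
Why: Acidic fluoride cleaves the Si–O bond of the secondary silyl ether while the acid-stable vinylogous-acid pyranone survives, and the C–O bond at the stereocentre is not broken, so the (S) configuration is retained.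

Step 13
Reactants: 16 2-acetyl-3-hydroxy-4,5-dimethoxybenzaldehyde; 24 4-hydroxy-6-[(2S)-2-hydroxypropyl]-2H-pyran-2-one
Product: 26 3-[(2-acetyl-3-hydroxy-4,5-dimethoxyphenyl)methyl]-4-hydroxy-6-[(2S)-2-hydroxypropyl]-2H-pyran-2-one, via alkylidene pyrandione 25 (not isolated)
Conditions: L-proline (cat.), Hantzsch ester (diethyl 2,6-dimethyl-1,4-dihydropyridine-3,5-dicarboxylate), EtOH, 25 → 40 °C
Reagents that add atoms: none
Why: Organocatalytic three-component reductive alkylation in which amine-catalysed Knoevenagel condensation at C3 of the 4-hydroxypyranone gives the electrophilic alkylidene, which is reduced in situ by conjugate hydride transfer from the Hantzsch ester before a second pyranone can add; no stereocentre is formed and the remote (S)-carbinol is unaffected.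

Step 14
Reactants: 26 3-[(2-acetyl-3-hydroxy-4,5-dimethoxyphenyl)methyl]-4-hydroxy-6-[(2S)-2-hydroxypropyl]-2H-pyran-2-one
Product: 27 Penicanesin D, 3-[(2-acetyl-3,4-dihydroxy-5-methoxyphenyl)methyl]-4-hydroxy-6-[(2S)-2-hydroxypropyl]-2H-pyran-2-one
Conditions: BCl3 (excess), CH2Cl2, −78 → 0 °C; then H2O
Reagents that add atoms: none
Why: Chelation-directed ether cleavage in which the aryloxy-dichloroborane formed at the phenol delivers boron to the adjacent, sterically twisted central methoxy oxygen so that chloride removes its methyl group as a cyclic catechol borate forms, while the outer methoxy group (para to the acetyl group, no neighbouring OH) should remain and the borate esters of the other hydroxyl groups are hydrolysed on work-up at low temperature without substitution at the carbinol.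

**Compound list**

1 | methyl methoxyacetate | COCC(=O)OC | starting material
2 | N-methoxy-N-methylacetamide | CON(C)C(C)=O | starting material
3 | lithium 1,2-dimethoxyethen-1-olate (lithium enolate of 1) | [Li]OC(OC)=COC | intermediate (not isolated)
4 | methyl 2-methoxy-3-oxobutanoate (racemic) | CC(=O)C(OC)C(=O)OC | intermediate
5 | methyl 2,3,3-trimethoxybutanoate (racemic dimethyl ketal) | CC(OC)(OC)C(OC)C(=O)OC | intermediate (not isolated)
6 | methyl 2,3-dimethoxybut-2-enoate (E/Z mixture) | CC(OC)=C(OC)C(=O)OC | intermediate
7 | lithium 1,2,3-trimethoxybuta-1,3-dien-1-olate (lithium dienolate of 6) | [Li]OC(OC)=C(OC)C(OC)=C | intermediate (not isolated)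
8 | 1,2,3-trimethoxy-1-(trimethylsilyloxy)buta-1,3-diene | C=C(OC)C(OC)=C(OC)O[Si](C)(C)C | intermediate
9 | tert-butyldimethyl(prop-2-yn-1-yloxy)silane | C#CCO[Si](C)(C)C(C)(C)C | starting material
10 | [3-{[tert-butyl(dimethyl)silyl]oxy}prop-1-yn-1-yl]lithium | [Li]C#CCO[Si](C)(C)C(C)(C)C | intermediate (not isolated)
11 | 5-{[tert-butyl(dimethyl)silyl]oxy}pent-3-yn-2-one | CC(=O)C#CCO[Si](C)(C)C(C)(C)C | intermediate
12 | 1-[2-({[tert-butyl(dimethyl)silyl]oxy}methyl)-4,5,6-trimethoxy-6-(trimethylsilyloxy)cyclohexa-1,4-dien-1-yl]ethan-1-one (racemic cycloadduct) | CC(=O)C1=C(CO[Si](C)(C)C(C)(C)C)CC(OC)=C(OC)C1(OC)O[Si](C)(C)C | intermediate (not isolated)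
13 | 1-[6-({[tert-butyl(dimethyl)silyl]oxy}methyl)-3,4-dimethoxy-2-(trimethylsilyloxy)phenyl]ethan-1-one | CC(=O)c1c(O[Si](C)(C)C)c(OC)c(OC)cc1CO[Si](C)(C)C(C)(C)C | intermediate (not isolated)
14 | 1-[6-({[tert-butyl(dimethyl)silyl]oxy}methyl)-2-hydroxy-3,4-dimethoxyphenyl]ethan-1-one | CC(=O)c1c(O)c(OC)c(OC)cc1CO[Si](C)(C)C(C)(C)C | intermediate
15 | 1-[2-hydroxy-6-(hydroxymethyl)-3,4-dimethoxyphenyl]ethan-1-one | CC(=O)c1c(O)c(OC)c(OC)cc1CO | intermediate
16 | 2-acetyl-3-hydroxy-4,5-dimethoxybenzaldehyde | CC(=O)c1c(O)c(OC)c(OC)cc1C=O | intermediate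
17 | methyl (3S)-3-hydroxybutanoate | C[C@H](O)CC(=O)OC | starting material
18 | methyl (3S)-3-{[tert-butyl(dimethyl)silyl]oxy}butanoate | C[C@H](O[Si](C)(C)C(C)(C)C)CC(=O)OC | intermediate
19 | (3S)-3-{[tert-butyl(dimethyl)silyl]oxy}-N-methoxy-N-methylbutanamide | C[C@H](O[Si](C)(C)C(C)(C)C)CC(=O)N(C)OC | intermediate
20 | methyl acetoacetate (methyl 3-oxobutanoate) | CC(=O)CC(=O)OC | starting material
21 | lithium sodium 1-methoxybuta-1,3-diene-1,3-bis(olate) (dianion of 20) | COC(O[Na])=CC(O[Li])=C | intermediate (not isolated)
22 | methyl (7S)-7-{[tert-butyl(dimethyl)silyl]oxy}-3,5-dioxooctanoate | C[C@H](O[Si](C)(C)C(C)(C)C)CC(=O)CC(=O)CC(=O)OC | intermediate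
23 | 6-[(2S)-2-{[tert-butyl(dimethyl)silyl]oxy}propyl]-4-hydroxy-2H-pyran-2-one | C[C@H](O[Si](C)(C)C(C)(C)C)Cc1cc(O)cc(=O)o1 | intermediate
24 | 4-hydroxy-6-[(2S)-2-hydroxypropyl]-2H-pyran-2-one | C[C@H](O)Cc1cc(O)cc(=O)o1 | intermediate
25 | 3-[(2-acetyl-3-hydroxy-4,5-dimethoxyphenyl)methylidene]-6-[(2S)-2-hydroxypropyl]-2H-pyran-2,4(3H)-dione (alkene geometry not defined) | CC(=O)c1c(O)c(OC)c(OC)cc1C=C1C(=O)C=C(C[C@H](C)O)OC1=O | intermediate (not isolated)
26 | 3-[(2-acetyl-3-hydroxy-4,5-dimethoxyphenyl)methyl]-4-hydroxy-6-[(2S)-2-hydroxypropyl]-2H-pyran-2-one | COc1cc(Cc2c(O)cc(C[C@H](C)O)oc2=O)c(C(C)=O)c(O)c1OC | intermediate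
27 | Penicanesin D, 3-[(2-acetyl-3,4-dihydroxy-5-methoxyphenyl)methyl]-4-hydroxy-6-[(2S)-2-hydroxypropyl]-2H-pyran-2-one | COc1cc(Cc2c(O)cc(C[C@H](C)O)oc2=O)c(C(C)=O)c(O)c1O | target

**Summary**

Total step count: 14. Longest linear sequence: 8 steps (steps 1, 2, 3, 5, 6, 7, 13, 14); the pyranone branch (steps 8–12) joins at step 13.

**Steps most likely to fail, with fallbacks**

Step 5 (benzannulation). The internal ynone may add too slowly, so that hydrolysis or oligomerisation of the moisture-sensitive diene wins, or the adduct may fail to close and aromatise cleanly. The fallback keeps the same ring construction but uses a more electron-poor dienophile. It sets out from 9 and 8: formylation of the lithium acetylide with DMF (n-BuLi, THF, −78 °C; DMF; inverse quench into aq. KH2PO4) should give 4-{[tert-butyl(dimethyl)silyl]oxy}but-2-ynal F1, which has the same polarisation as the ynone. Thermal cycloaddition with 8 (PhMe, 0 → 25 °C, no Lewis acid, so that the alkyne and not the formyl group reacts) should give the cycloadduct 2-({[tert-butyl(dimethyl)silyl]oxy}methyl)-4,5,6-trimethoxy-6-(trimethylsilyloxy)cyclohexa-1,4-diene-1-carbaldehyde F2. Loss of methanol then gives the aryl silyl ether 6-({[tert-butyl(dimethyl)silyl]oxy}methyl)-3,4-dimethoxy-2-(trimethylsilyloxy)benzaldehyde F3, and the same mild acid work-up gives 6-({[tert-butyl(dimethyl)silyl]oxy}methyl)-2-hydroxy-3,4-dimethoxybenzaldehyde F4. Addition of MeMgBr (excess, THF, −78 → 0 °C) to the aldehyde of the magnesium phenoxide should give the carbinol 1-[6-({[tert-butyl(dimethyl)silyl]oxy}methyl)-2-hydroxy-3,4-dimethoxyphenyl]ethan-1-ol F5. Oxidation of this benzylic alcohol with MnO2 (CH2Cl2, 25 °C) comes back to the route at 14.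

Step 13 (reductive alkylation). Conjugate hydride transfer to the hindered, electron-rich alkylidene may be outrun by addition of a second pyranone, or by amine-promoted aldol condensation between the neighbouring acetyl and formyl groups. The fallback sets out from 16 and 24 and traps the alkylidene with a thiol instead of reducing it in the same flask. Three-component condensation with thiophenol (PhSH, AcOH, piperidine (cat.), EtOH, 25 → 60 °C) should give the sulfide 3-[(2-acetyl-3-hydroxy-4,5-dimethoxyphenyl)(phenylsulfanyl)methyl]-4-hydroxy-6-[(2S)-2-hydroxypropyl]-2H-pyran-2-one F6 as a mixture of epimers at the benzylic carbon. Reductive desulfurisation (Raney Ni, EtOH, 25 °C) removes that centre and comes back to the route at 26.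

Step 14 (demethylation). Prolonged exposure of the fully assembled molecule to BCl3 may lead to over-cleavage of the outer methyl ether, chloride substitution with loss of configuration at the secondary carbinol, or fragmentation at the doubly activated benzylic methylene. The fallback moves the ether cleavage ahead of the fragment union, so that the stereocentre never meets the Lewis acid and the site selectivity is settled on a simple intermediate. It sets out from 16: BCl3 (CH2Cl2, −78 → 0 °C; then H2O) should give 2-acetyl-3,4-dihydroxy-5-methoxybenzaldehyde F7. Reductive alkylation of 24 with F7 under the conditions of step 13 (L-proline (cat.), Hantzsch ester, EtOH) should pass through the alkylidene 3-[(2-acetyl-3,4-dihydroxy-5-methoxyphenyl)methylidene]-6-[(2S)-2-hydroxypropyl]-2H-pyran-2,4(3H)-dione F8 and come back to the route directly at the target 27.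

**Further compounds**

F1 | step 5 | 4-{[tert-butyl(dimethyl)silyl]oxy}but-2-ynal | O=CC#CCO[Si](C)(C)C(C)(C)C
F2 | step 5 | 2-({[tert-butyl(dimethyl)silyl]oxy}methyl)-4,5,6-trimethoxy-6-(trimethylsilyloxy)cyclohexa-1,4-diene-1-carbaldehyde (racemic) | O=CC1=C(CO[Si](C)(C)C(C)(C)C)CC(OC)=C(OC)C1(OC)O[Si](C)(C)C
F3 | step 5 | 6-({[tert-butyl(dimethyl)silyl]oxy}methyl)-3,4-dimethoxy-2-(trimethylsilyloxy)benzaldehyde | O=Cc1c(O[Si](C)(C)C)c(OC)c(OC)cc1CO[Si](C)(C)C(C)(C)C
F4 | step 5 | 6-({[tert-butyl(dimethyl)silyl]oxy}methyl)-2-hydroxy-3,4-dimethoxybenzaldehyde | O=Cc1c(O)c(OC)c(OC)cc1CO[Si](C)(C)C(C)(C)C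
F5 | step 5 | 1-[6-({[tert-butyl(dimethyl)silyl]oxy}methyl)-2-hydroxy-3,4-dimethoxyphenyl]ethan-1-ol (racemic) | CC(O)c1c(O)c(OC)c(OC)cc1CO[Si](C)(C)C(C)(C)C
F6 | step 13 | 3-[(2-acetyl-3-hydroxy-4,5-dimethoxyphenyl)(phenylsulfanyl)methyl]-4-hydroxy-6-[(2S)-2-hydroxypropyl]-2H-pyran-2-one (epimers at the benzylic carbon) | CC(=O)c1c(O)c(OC)c(OC)cc1C(Sc1ccccc1)c1c(O)cc(C[C@H](C)O)oc1=O
F7 | step 14 | 2-acetyl-3,4-dihydroxy-5-methoxybenzaldehyde | CC(=O)c1c(O)c(O)c(OC)cc1C=O
F8 | step 14 | 3-[(2-acetyl-3,4-dihydroxy-5-methoxyphenyl)methylidene]-6-[(2S)-2-hydroxypropyl]-2H-pyran-2,4(3H)-dione (alkene geometry not defined) | CC(=O)c1c(O)c(O)c(OC)cc1C=C1C(=O)C=C(C[C@H](C)O)OC1=O
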